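The route rests on detaching ring A (C4a, C5, C6, C7, C8, C8a) from an intact, already arylated ring C. One operation, a Danheiser benzannulation, puts it back. Light converts a pyranonyl diazomethyl ketone into a vinylketene, tert-butoxyethyne adds, and 4π opening followed by 6π closure onto the pyranone C2=C3 edge (future C8a–C4a) gives the resorcinol. The step exploits the meta oxygen pattern of ring A: the ketene carbonyl becomes the free 5-OH chelated to the C4 carbonyl, the ynol ether oxygen becomes a masked 7-O, so both emerge differentiated. The precursor is kojic acid bearing ring B at C6, a MOM ether on the future 3-O and COCHN2 in place of CH2OH.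

Key step: step 10

Assumption: the target is taken as the free bis(hydrogen sulfate) exactly as drawn. This acid form is prone to self-catalysed loss of the 3-sulfate, so the dipotassium salt 28 is the purified storage form and the acid is released from it in the last step.

Step 1
Reactants: 1 kojic acid (5-hydroxy-2-(hydroxymethyl)-4H-pyran-4-one)
Product: 2 6-bromokojic acid (2-bromo-3-hydroxy-6-(hydroxymethyl)-4H-pyran-4-one)
Conditions: NBS (1.05 equiv), DMF, 0 °C to rt, dark
Reagents that add atoms: N-bromosuccinimide O=C1CCC(=O)N1Br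
Why: Electrophilic bromination of an enol: the 5-OH makes C6 (the site where kojic acid also undergoes aldol and Mannich reactions) the only strongly nucleophilic ring carbon, so one equivalent of NBS should substitute there and leave C3 and the CH2OH alone.

Step 2
Reactants: 2 6-bromokojic acid
Product: 3 6-bromo-2-(hydroxymethyl)-5-(methoxymethoxy)-4H-pyran-4-one
Conditions: MOMCl (1.05 equiv), K2CO3 (1.2 equiv), acetone, 0 °C to rt
Reagents that add atoms: chloromethyl methyl ether COCCl
Why: Williamson-type O-alkylation: carbonate ionises only the bromine-acidified enolic OH and not the primary alcohol, so a single equivalent of MOMCl should be consumed at the enolate oxygen, in line with the familiar selective 5-O-alkylation of kojic acid.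

Step 3
Reactants: 4 4-bromo-2-methoxyphenol
Product: 5 1-(benzyloxy)-4-bromo-2-methoxybenzene
Conditions: BnBr (1.1 equiv), K2CO3 (1.5 equiv), DMF, rt
Reagents that add atoms: benzyl bromide BrCc1ccccc1
Why: Williamson ether synthesis on a phenoxide; benzyl is chosen because it should outlast base, oxidant, light and TFA and leave at the end by neutral hydrogenolysis, which sulfate monoester salts tolerate.

Step 4
Reactants: 5 1-(benzyloxy)-4-bromo-2-methoxybenzene
Product: 8 (4-benzyloxy-3-methoxyphenyl)boronic acid, via aryllithium 6 (not isolated), via lithium aryltriisopropoxyborate 7 (not isolated)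
Conditions: n-BuLi (1.05 equiv), THF, −78 °C; B(OiPr)3 (1.3 equiv), −78 °C to rt; 1 M HCl, 0 °C
Reagents that add atoms: triisopropyl borate CC(C)OB(OC(C)C)OC(C)C; water O; n-butyllithium [Li]CCCC (lithium stays only in 6 and 7)
Why: Bromine–lithium exchange at −78 °C outruns benzylic deprotonation, the hindered borate stops at the mono-aryl ate complex 7, and mild acid hydrolyses it to the boronic acid.

Step 5
Reactants: 3 6-bromo-2-(hydroxymethyl)-5-(methoxymethoxy)-4H-pyran-4-one; 8 (4-benzyloxy-3-methoxyphenyl)boronic acid
Product: 9 6-(4-benzyloxy-3-methoxyphenyl)-2-(hydroxymethyl)-5-(methoxymethoxy)-4H-pyran-4-one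
Conditions: Pd(dppf)Cl2 (3 mol %), K3PO4 (2.5 equiv), 1,4-dioxane/H2O 10:1, 80 °C, Ar
Reagents that add atoms: none
Why: Suzuki–Miyaura coupling: the C6–Br bond belongs to a β-bromo enone and should add readily to zerovalent palladium, phosphate in a water-poor medium limits hydroxide attack on the pyranone, and the MOM ether and free CH2OH are spectators.

Step 6
Reactants: 9 6-(4-benzyloxy-3-methoxyphenyl)-2-(hydroxymethyl)-5-(methoxymethoxy)-4H-pyran-4-one
Product: 11 6-(4-benzyloxy-3-methoxyphenyl)-5-(methoxymethoxy)-4-oxo-4H-pyran-2-carboxylic acid, via aldehyde 10 (not isolated)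
Conditions: TEMPO (0.2 equiv), PhI(OAc)2 (2.4 equiv), MeCN/H2O 1:1, rt
Reagents that add atoms: water O
Why: Oxoammonium (TEMPO) oxidation: the alcohol goes to aldehyde 10 and its hydrate goes on to the acid in one pot, in a medium no more acidic than acetic acid and free of chlorine-based co-oxidants, so the MOM and benzyl ethers and the electron-rich ring B should be untouched.

Step 7
Reactants: 11 6-(4-benzyloxy-3-methoxyphenyl)-5-(methoxymethoxy)-4-oxo-4H-pyran-2-carboxylic acid
Product: 13 6-(4-benzyloxy-3-methoxyphenyl)-2-(diazoacetyl)-5-(methoxymethoxy)-4H-pyran-4-one, via mixed isobutyl carbonic anhydride 12 (not isolated)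
Conditions: i-BuOCOCl (1.05 equiv), N-methylmorpholine (1.1 equiv), THF, −20 °C, filter; CH2N2 (3 equiv, dried Et2O solution), 0 °C, dark; excess swept out with N2
Reagents that add atoms: diazomethane C=[N+]=[N-]; isobutyl chloroformate CC(C)COC(=O)Cl (its atoms stay only in 12)
Why: Acylation of diazomethane (first half of the Arndt–Eistert sequence): HCl-free activation spares the MOM ether, CH2N2 attacks the more electrophilic pyranone-bound carbonyl of 12, the expelled isobutyl carbonate takes the proton and collapses to CO2 and isobutanol, and the pyranone should behave as a heteroarene (as chromone-2-carbonyl derivatives do) rather than as a dipolarophile at 0 °C.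

Step 8
Reactants: 14 trichloroethylene
Product: 16 (E)-1-tert-butoxy-1,2-dichloroethene, via dichloroacetylene 15 (not isolated)
Conditions: KOtBu (1.1 equiv), THF, −40 °C to rt, Ar, closed system
Reagents that add atoms: potassium tert-butoxide CC(C)(C)[O-].[K+]
Why: Elimination–addition: tert-butoxide removes HCl from 14 and the transient, hazardous alkyne 15, never allowed to leave the solution, takes up tert-butanol by anti addition, which places the two chlorines trans (E alkene), as in the established dichlorovinyl ether route from hindered alcohols.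

Step 9
Reactants: 16 (E)-1-tert-butoxy-1,2-dichloroethene
Product: 19 tert-butoxyethyne, via chloroalkyne 17 (not isolated), via lithium tert-butoxyacetylide 18 (not isolated)
Conditions: n-BuLi (2.1 equiv), Et2O, −78 to −30 °C; H2O, −78 to 0 °C; distil under reduced pressure, bath ≤ 25 °C; store at −20 °C and use fresh
Reagents that add atoms: n-butyllithium [Li]CCCC (lithium stays only in 18)
Why: Vinylic deprotonation with loss of LiCl gives chloroalkyne 17, a second equivalent of n-BuLi performs chlorine–lithium exchange to acetylide 18, and cold protonation releases the terminal ynol ether, which is kept cold because it loses isobutene by a retro-ene reaction on warming.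

Step 10
Reactants: 13 6-(4-benzyloxy-3-methoxyphenyl)-2-(diazoacetyl)-5-(methoxymethoxy)-4H-pyran-4-one; 19 tert-butoxyethyne
Product: 24 4'-O-benzyl-7-O-tert-butyl-3-O-(methoxymethyl)isorhamnetin, via pyranonylketene 20 (not isolated), via vinylcyclobutenone 21 (not isolated), via dienylketene 22 (not isolated), via cyclohexadienone 23 (not isolated)
Conditions: 19 (4 equiv), CH2Cl2 (0.02 M), hν (365 nm LED, or Hg lamp through uranium glass, λ > 340 nm; batch or FEP flow coil), 10–15 °C, Ar; evaporate at ≤ 20 °C; toluene, 80 °C
Reagents that add atoms: none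
Why: Light expels N2 from 13 with a 1,2-shift of the pyranonyl group (photo-Wolff) to give ketene 20, and the unsubstituted, nucleophilic carbon of ynol ether 19 attacks the ketene carbonyl carbon, so the [2+2] forms C5–C6 and C7–C8 and gives cyclobutenone 21. Light or the later warming opens 21 by 4π electrocyclic cleavage of the C5–C8 bond to dienylketene 22, ring A then closes by a 6π electrocyclisation that joins the ketene carbon (C5) to the unsubstituted pyranone C3 (C4a), and dienone 23, whose C4a–H lies between two carbonyls, enolises to phenol 24. The closest known reaction type is the second-generation Danheiser benzannulation of alkenyl and heteroaryl diazomethyl ketones with alkoxy- or siloxyalkynes, the weakly aromatic pyranone C2=C3 bond here playing the vinyl part. The step needs regioselectivity in the [2+2], which the polarisation of 19 secures (7-O ends meta to 5-OH), whereas the closure has no choice because the other neighbour of pyranone C2 is the ring oxygen. No stereocentre is kept, since C4 of 21 and C4a of 23 are transient and racemic. Long-wavelength light addresses the diazo ketone rather than the aryl-pyranone chromophore, 13 carries no OH that could trap 20, the chelated 5-OH of 24 is a poor ketene trap, and 19 is stripped cold before the heating because it fragments to ketene and isobutene when warmed.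

Step 11
Reactants: 24 4'-O-benzyl-7-O-tert-butyl-3-O-(methoxymethyl)isorhamnetin
Product: 25 4'-O-benzylisorhamnetin
Conditions: TFA/CH2Cl2 1:1, Et3SiH (4 equiv), 0 °C to rt
Reagents that add atoms: none
Why: Acidolysis of an aryl tert-butyl ether and an enol-type MOM acetal: in both cases the acidic flavonol oxygen is the leaving group, Et3SiH quenches the tert-butyl and methoxymethyl cations by hydride transfer before they can alkylate the nucleophilic C6 and C8, and the benzyl ether, deactivated by conjugation with the chromone, should survive because no sulfide-type soft nucleophile (which together with TFA strips aryl benzyl ethers) is present.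

Step 12
Reactants: 25 4'-O-benzylisorhamnetin
Product: 27 dipotassium 4'-O-benzylisorhamnetin 3,7-disulfate, via bis(pyridinium) disulfate 26 (not isolated)
Conditions: SO3·pyridine (3 equiv), DMF, 0 °C to rt; aq KHCO3 to pH 7.5; Sephadex LH-20 (H2O/MeOH)
Reagents that add atoms: sulfur trioxide–pyridine complex O=S(=O)([O-])[n+]1ccccc1; potassium hydrogen carbonate [K+].OC([O-])=O
Why: O-sulfonation with an amine–SO3 complex: the acidic 7-OH and the enolic 3-OH react at room temperature, the 4'-oxygen is blocked, the 5-OH locked in a strong hydrogen bond to the C4 carbonyl resists sulfation unless a large excess and heat are used, and KHCO3 turns pyridinium salt 26 into the stable dipotassium salt.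

Step 13
Reactants: 27 dipotassium 4'-O-benzylisorhamnetin 3,7-disulfate
Product: 28 dipotassium isorhamnetin 3,7-disulfate
Conditions: H2 (1 atm), Pd/C (10 wt %), MeOH/H2O, pH 7 (trace KHCO3), rt
Reagents that add atoms: none
Why: Catalytic hydrogenolysis of an aryl benzyl ether, to which sulfate monoester salts and the tetrasubstituted C2=C3 bond of a flavonol are inert at atmospheric pressure in neutral medium.

Step 14
Reactants: 28 dipotassium isorhamnetin 3,7-disulfate
Product: 29 isorhamnetin 3,7-di-O-sulfate (target, acid form)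
Conditions: sulfonated polystyrene resin (H+ form), H2O, 0–4 °C; freeze-dry at once
Reagents that add atoms: none
Why: Cation exchange swaps K+ for H+ without adding any soluble strong acid, and low temperature with immediate freeze-drying limits the self-catalysed hydrolysis to which the 3-sulfate is most prone.

Compound list
1 | kojic acid | O=c1cc(CO)occ1O | starting material
2 | 6-bromokojic acid (2-bromo-3-hydroxy-6-(hydroxymethyl)-4H-pyran-4-one) | O=c1cc(CO)oc(Br)c1O | intermediate
3 | 6-bromo-2-(hydroxymethyl)-5-(methoxymethoxy)-4H-pyran-4-one | O=c1cc(CO)oc(Br)c1OCOC | intermediate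
4 | 4-bromo-2-methoxyphenol | COc1cc(Br)ccc1O | starting material
5 | 1-(benzyloxy)-4-bromo-2-methoxybenzene | COc1cc(Br)ccc1OCc1ccccc1 | intermediate
6 | (4-benzyloxy-3-methoxyphenyl)lithium | COc1cc([Li])ccc1OCc1ccccc1 | intermediate
7 | lithium (4-benzyloxy-3-methoxyphenyl)triisopropoxyborate | COc1cc([B-](OC(C)C)(OC(C)C)OC(C)C)ccc1OCc1ccccc1.[Li+] | intermediate
8 | (4-benzyloxy-3-methoxyphenyl)boronic acid | COc1cc(B(O)O)ccc1OCc1ccccc1 | intermediate
9 | 6-(4-benzyloxy-3-methoxyphenyl)-2-(hydroxymethyl)-5-(methoxymethoxy)-4H-pyran-4-one | COCOc1c(-c2ccc(OCc3ccccc3)c(OC)c2)oc(CO)cc1=O | intermediate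
10 | 6-(4-benzyloxy-3-methoxyphenyl)-5-(methoxymethoxy)-4-oxo-4H-pyran-2-carbaldehyde | COCOc1c(-c2ccc(OCc3ccccc3)c(OC)c2)oc(C=O)cc1=O | intermediate
11 | 6-(4-benzyloxy-3-methoxyphenyl)-5-(methoxymethoxy)-4-oxo-4H-pyran-2-carboxylic acid | COCOc1c(-c2ccc(OCc3ccccc3)c(OC)c2)oc(C(=O)O)cc1=O | intermediate
12 | mixed anhydride of 11 with isobutyl hydrogen carbonate | COCOc1c(-c2ccc(OCc3ccccc3)c(OC)c2)oc(C(=O)OC(=O)OCC(C)C)cc1=O | intermediate
13 | 6-(4-benzyloxy-3-methoxyphenyl)-2-(diazoacetyl)-5-(methoxymethoxy)-4H-pyran-4-one | COCOc1c(-c2ccc(OCc3ccccc3)c(OC)c2)oc(C(=O)C=[N+]=[N-])cc1=O | intermediate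
14 | trichloroethylene | ClC=C(Cl)Cl | starting material
15 | dichloroacetylene | ClC#CCl | intermediate
16 | (E)-1-tert-butoxy-1,2-dichloroethene | CC(C)(C)O/C(Cl)=C\Cl | intermediate
17 | 1-tert-butoxy-2-chloroethyne | CC(C)(C)OC#CCl | intermediate
18 | lithium tert-butoxyacetylide | CC(C)(C)OC#C[Li] | intermediate
19 | tert-butoxyethyne | CC(C)(C)OC#C | intermediate
20 | [6-(4-benzyloxy-3-methoxyphenyl)-5-(methoxymethoxy)-4-oxo-4H-pyran-2-yl]ketene | COCOc1c(-c2ccc(OCc3ccccc3)c(OC)c2)oc(C=C=O)cc1=O | intermediate
21 | 3-tert-butoxy-4-(pyranon-2-yl)cyclobut-2-en-1-one (racemic at C4) | COCOc1c(-c2ccc(OCc3ccccc3)c(OC)c2)oc(C2C(=O)C=C2OC(C)(C)C)cc1=O | intermediate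
22 | (E)-3-tert-butoxy-4-(pyranon-2-yl)buta-1,3-dien-1-one, pyranonyl cis to the ketenyl group | COCOc1c(-c2ccc(OCc3ccccc3)c(OC)c2)oc(/C=C(OC(C)(C)C)\C=C=O)cc1=O | intermediate
23 | 4a-H keto tautomer of 24 (4aH-chromene-4,5-dione, racemic at C4a) | COCOC1=C(c2ccc(OCc3ccccc3)c(OC)c2)OC2=CC(OC(C)(C)C)=CC(=O)C2C1=O | intermediate
24 | 2-(4-benzyloxy-3-methoxyphenyl)-7-tert-butoxy-5-hydroxy-3-(methoxymethoxy)-4H-chromen-4-one | COCOc1c(-c2ccc(OCc3ccccc3)c(OC)c2)oc2cc(OC(C)(C)C)cc(O)c2c1=O | intermediate
25 | 4'-O-benzylisorhamnetin (2-(4-benzyloxy-3-methoxyphenyl)-3,5,7-trihydroxy-4H-chromen-4-one) | COc1cc(-c2oc3cc(O)cc(O)c3c(=O)c2O)ccc1OCc1ccccc1 | intermediate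
26 | bis(pyridinium) 4'-O-benzylisorhamnetin 3,7-disulfate | COc1cc(-c2oc3cc(OS(=O)(=O)[O-])cc(O)c3c(=O)c2OS(=O)(=O)[O-])ccc1OCc1ccccc1.c1cc[nH+]cc1.c1cc[nH+]cc1 | intermediate
27 | dipotassium 4'-O-benzylisorhamnetin 3,7-disulfate | COc1cc(-c2oc3cc(OS(=O)(=O)[O-])cc(O)c3c(=O)c2OS(=O)(=O)[O-])ccc1OCc1ccccc1.[K+].[K+] | intermediate
28 | dipotassium isorhamnetin 3,7-disulfate | COc1cc(-c2oc3cc(OS(=O)(=O)[O-])cc(O)c3c(=O)c2OS(=O)(=O)[O-])ccc1O.[K+].[K+] | intermediate
29 | isorhamnetin 3,7-di-O-sulfate | COc1cc(-c2oc3cc(OS(=O)(=O)O)cc(O)c3c(=O)c2OS(=O)(=O)O)ccc1O | target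

Total step count: 14. Longest linear sequence: 10 steps (1, 2, 5, 6, 7, 10, 11, 12, 13, 14). The boronic acid branch (steps 3, 4) and the ynol ether branch (steps 8, 9) run in parallel.

Steps most likely to fail

Step 10. The process to fear is competing photochemistry of the aryl-pyranone chromophore running alongside nitrogen loss. This could be skeletal rearrangement of the 4-pyranone, or hydrogen abstraction from the OCH2O group by the excited C4 carbonyl. Self-condensation of the ketene is a further risk. The fallback makes the same ketene in the dark by dehydrochlorination, and it sets out from 13.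
- PhCO2Ag (cat.), Et3N, THF/H2O, rt, dark (Arndt–Eistert homologation, ketene trapped by water) should give [6-(4-benzyloxy-3-methoxyphenyl)-5-(methoxymethoxy)-4-oxo-4H-pyran-2-yl]acetic acid F1. It is kept cold because it is a vinylogous β-keto acid.
- 1-Chloro-N,N,2-trimethylprop-1-en-1-amine in CH2Cl2 at 0 °C converts it, without free HCl, into the corresponding acetyl chloride F2.
- Slow addition of Et3N to F2 and excess 19 in CH2Cl2 at 0 °C releases ketene 20, which is intercepted as cyclobutenone 21.
- After cold removal of 19, warming in toluene carries 21 through 22 and 23, and the route is rejoined at 24.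

Step 7. The processes to fear are dipolar addition of diazomethane across the acyl-activated C2=C3 bond of the pyranone and misdirected attack at the carbonate carbonyl of 12. The fallback replaces acylation of diazomethane by diazo transfer onto a methyl ketone, and it sets out from 11.
- EtSH, EDC·HCl, DMAP (cat.), CH2Cl2 should give the S-ethyl thioester F3.
- MeZnI, PdCl2(PPh3)2 (cat.), toluene/THF, rt (Fukuyama ketone synthesis, whose organozinc reagent leaves the pyranone carbonyl alone) gives 2-acetyl-6-(4-benzyloxy-3-methoxyphenyl)-5-(methoxymethoxy)-4H-pyran-4-one F4.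
- LiN(SiMe3)2, THF, −78 °C, then CF3CO2CH2CF3 gives the trifluoroacetylated 1,3-diketone F5, which is used crude.
- MsN3, Et3N, H2O, MeCN, rt transfers the diazo group with loss of the trifluoroacetyl unit (detrifluoroacetylative diazo transfer), and the route is rejoined at 13.

Step 12. The processes to fear are incomplete sulfation at the hindered 3-OH, creeping over-sulfation at the 5-OH, and loss of the 3-sulfate during work-up. All of these lead to ionic mixtures that are hard to separate. The fallback installs neutral, chromatographable sulfate diesters, and it sets out from 25.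
- 2,2,2-Trichloroethyl chlorosulfate (2.2 equiv), Et3N, DMAP, THF, 0 °C should give 4'-O-benzylisorhamnetin 3,7-bis(2,2,2-trichloroethyl sulfate) F6, purified on silica gel.
- Pd/C, HCO2NH4, MeOH, rt then removes both trichloroethyl groups and the benzyl ether in one reductive operation to give diammonium isorhamnetin 3,7-disulfate F7.
- F7 is passed through the same acid-form resin as in step 14, and the route is rejoined at 29.

Further compounds
F1 | step 10 | [6-(4-benzyloxy-3-methoxyphenyl)-5-(methoxymethoxy)-4-oxo-4H-pyran-2-yl]acetic acid | COCOc1c(-c2ccc(OCc3ccccc3)c(OC)c2)oc(CC(=O)O)cc1=O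
F2 | step 10 | [6-(4-benzyloxy-3-methoxyphenyl)-5-(methoxymethoxy)-4-oxo-4H-pyran-2-yl]acetyl chloride | COCOc1c(-c2ccc(OCc3ccccc3)c(OC)c2)oc(CC(=O)Cl)cc1=O
F3 | step 7 | S-ethyl 6-(4-benzyloxy-3-methoxyphenyl)-5-(methoxymethoxy)-4-oxo-4H-pyran-2-carbothioate | COCOc1c(-c2ccc(OCc3ccccc3)c(OC)c2)oc(C(=O)SCC)cc1=O
F4 | step 7 | 2-acetyl-6-(4-benzyloxy-3-methoxyphenyl)-5-(methoxymethoxy)-4H-pyran-4-one | COCOc1c(-c2ccc(OCc3ccccc3)c(OC)c2)oc(C(C)=O)cc1=O
F5 | step 7 | 1-[6-(4-benzyloxy-3-methoxyphenyl)-5-(methoxymethoxy)-4-oxo-4H-pyran-2-yl]-4,4,4-trifluorobutane-1,3-dione | COCOc1c(-c2ccc(OCc3ccccc3)c(OC)c2)oc(C(=O)CC(=O)C(F)(F)F)cc1=O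
F6 | step 12 | 4'-O-benzylisorhamnetin 3,7-bis(2,2,2-trichloroethyl sulfate) | COc1cc(-c2oc3cc(OS(=O)(=O)OCC(Cl)(Cl)Cl)cc(O)c3c(=O)c2OS(=O)(=O)OCC(Cl)(Cl)Cl)ccc1OCc1ccccc1
F7 | step 12 | diammonium isorhamnetin 3,7-disulfate | COc1cc(-c2oc3cc(OS(=O)(=O)[O-])cc(O)c3c(=O)c2OS(=O)(=O)[O-])ccc1O.[NH4+].[NH4+]
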